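# Proposed total synthesis of CNP0214356.1

Atom labels used throughout: C1 ketone carbon, C2=C3 alkene (C3 carries the methyl), C4 and C11 bridgeheads, C5 cyclobutane CH, C6 CMe2, C7 methacrylate carbon, C8 CH2, C9 isobutyrate carbon, C10 quaternary C–Me. With these labels the target is (4R,5S,7R,9R,10R,11R).

## Structural features

The target is a longipinane. Ring A is a 3-methylcyclohex-2-enone (C1–C2–C3–C4–C10–C11), ring B is a cyclobutane (C4–C5–C11–C10) sharing C4, C10 and C11 with ring A, and ring C is a seven-membered carbocycle (C5–C6–C7–C8–C9–C10, closed through C4 or C11) that spans the two one-carbon bridges C5 and C10. Ring B carries four contiguous stereocentres (C4, C5, C11 and the quaternary C10), and the arms C6 and C9 stand cis-1,3 across it on the face remote from the enone bridge, the crowded arrangement. C7 and C9 carry the two acyloxy groups anti to each other, each next to a quaternary carbon (C6, C10), with C8 a lone CH2 between them. Fragile groups are the methacrylate (Michael acceptor, radical trap), the enone flanked by the strained four-membered ring (sensitive to nucleophiles and to reducing radicals), and two different esters on similar hindered secondary hydroxyls. The real difficulty is twofold: building ring B with C6 and C9 syn, and fixing C7/C9 in the absolute sense. The core has a near mirror plane through C2, C5 and C10 that exchanges the C4 and C11 sides and is broken only by the distant C1 carbonyl and C3 methyl, so substrate control over the two possible anti arrays is expected to be weak. The key step exploits C8: a methylene between two carbinol carbons on quaternary centres is the retron of a one-carbon double nucleophile and a non-enolisable dialdehyde, whose two formyl arms on C5 and C10 are held parallel on one face of ring B.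

## Logic of the disconnections

30 ⇒ 28 (through 29). No skeletal bond is cut. The C1 carbonyl and the C2=C3 bond are traced to a C1 carbinol and an exocyclic C3 methylene. The reason is that the enone next to ring B is the most fragile array of the molecule, so it is released last. The gain is that every earlier step runs on a robust silyl ether and an unactivated alkene. The demand is an oxidation and a base-mediated alkene shift that spare both esters.

28 ⇒ 27 ⇒ 26 ⇒ 25. The O–Si bond at C1 and the two acyl–O bonds at O7 and O9 are cut. This leaves a diol with one protected carbinol. The demand is site selection between two hindered secondary hydroxyls; the less shielded O9–H is acylated first.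

25 ⇒ 22 (through 24 and 23). The C8–H bond is traced back to a C8–N bond. A nitro group at C8 turns this carbon into the nucleophile that can be joined to two carbonyl carbons. The demand is a radical denitration at an unactivated secondary carbon, with both hydroxyls capped so that no retro-nitroaldol reaction can start.

22 ⇒ 19 + 20 (through 21). C7–C8 and C8–C9 are cut, which opens ring C and removes three stereocentres. The reason is the retron named above; the gain is a bicyclic dialdehyde plus a one-carbon reagent. The demands are ring closure faster than a second intermolecular addition, and reagent control of C7 and C9 because the core offers almost none.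

19 ⇒ 18 ⇒ 17. No skeletal bond is cut. Both formyl carbons are traced to one lactone in which C7 is the carbonyl carbon and O9 the ring oxygen. The gain is that the two arms are tied together and need no separate protection. The demand is only reduction and oxidation.

17 ⇒ 16 ⇒ 15 ⇒ 14 ⇒ 12 + 13. The C5–H bond is traced to C5–O, then C5–C6 is cut, then the ester bond O9–C7. Cutting C5–C6 while C6 is tethered to O9 forces C6 onto the crowded face of C5 next to C9, which an untethered nucleophile would avoid. The gain is removal of the quaternary C6 and of the C5 stereocentre, leaving a cyclobutanone and the acyl bromide 13. The demands are addition to a hindered ketone and deoxygenation of a tertiary alcohol.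

12 ⇒ 11 ⇒ 8 (through 10 and 9). C5–C11 and C4–C10 are cut together, which opens rings A and B to an acyclic dienoic acid. The C10 quaternary centre then comes from alkene geometry and all ring stereocentres from one carbinol at C1. The demands are the crossed regiochemistry, facial control by C1, and an alkene that is still nucleophilic enough with two allylic oxygens.

8 ⇒ 7 ⇒ 6 ⇒ 5. The C9–O bond is cut, leaving an allylic methyl group. The gain is a geranate-type chain; the demand is E-selective allylic oxidation at the electron-rich alkene only.

5 ⇒ 4 ⇒ 2 + 3, and 2 ⇒ 1. C1–C2 is cut. This is the only step that has to create absolute configuration, by a catalytic vinylogous aldol addition of a five-carbon dienol ether to a five-carbon enal. The demand is γ-selectivity and high enantioselectivity.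

## Other disconnections considered

**Alternative 1:** The cut is C5–C11 of ring B, which opens the bicycle to the 3-methylcyclohexenone A2 carrying C5 as a secondary tosylate on C4. In the forward key step LiN(SiMe3)2 forms the cross-conjugated C11 enolate, which displaces the tosylate with inversion to give A1.
- In its favour: enolate alkylation of keto tosylates is an established entry to bicyclo[3.1.1]heptenones when the leaving group is primary. The enone is in place from the start. C5 is fixed stereospecifically in the ring-forming step. Postponing the gem-dimethyl group keeps the electrophilic carbon from being neopentylic.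
- Against it here: the leaving group is secondary, and in the transition state the chain on C5 must occupy the crowded position facing the C10 arm, so elimination can compete with four-ring closure. The C5 carbinol must be set beforehand next to C4. The two C6 methyl groups must later be introduced by enolate alkylation beside an enolisable enone. The C10 arm of A1 is an isopropenyl group, which leads to a methyl ketone and thus to an aldol-type closure of ring C; a formyl equivalent at C10 would be needed to serve the nitromethane annulation.
- Comparison: both plans join C11 to C5, the alternative by substitution and the chosen plan by a cycloaddition that forms C4–C10 at the same time. On the setting of C5 the alternative is the better: one stereospecific step against three steps and a tether (steps 10 to 12). The chosen plan is the better on the origin of absolute configuration (one catalytic aldol) and on the gem-dimethyl group, which arrives ready-made in 13. Up to the bicyclic stage the step counts should be about equal.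

**Alternative 2:** The cut is C4–C10, read as the result of a 1,2-shift; the precursor is the α-bromo bicyclo[3.2.1]octenedione A4. In the forward key step methoxide adds to the non-enolisable C9 ketone and the C4–C9 bond migrates to C10 with loss of bromide (quasi-Favorskii), giving the ester A3.
- In its favour: bicyclo[3.2.1]octanes are easier to assemble than bicyclo[3.1.1]heptanes. C9 is delivered at the acid oxidation level, and A3 already carries the whole C6–C7 arm as a 1,1-dimethylallyl group. The C10 methyl can then be added by ester enolate alkylation from the open outer face, which places C9 on the inner face as required.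
- Against it here: migration needs the C4–C9 bond anti-periplanar to C–Br, so the bromide configuration must be controlled. Methoxide can instead attack the enone or simply displace bromide. The product is more strained than the starting cyclopentanone. The vinyl group must later be cleaved without touching the enone. A4 needs its own asymmetric synthesis.
- Comparison: from the bicyclic stage to the dialdehyde the alternative is the better on step economy, since both arms are present at once and no tether or deoxygenation is needed. On the C10 quaternary centre the two plans are equal: both place C9 inward by working on the outer face (alkylation there, alkene geometry here). The chosen plan is the better on the predictability of ring-B formation and on the supply of a single enantiomer.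

**Alternative 3:** The cut is C1–C11 and C1–C2, with C1 supplied by CO, so ring A is closed last from A6, a cyclobutyl iodide (C11) bearing a Z-alkenylboronate (C2) on C4. In the forward key step, Pd(PPh3)4, light and CO turn the iodide into a cyclobutyl radical that is carbonylated and then coupled with the boronate, giving the enone A5.
- In its favour: the enone appears last and never meets nitronates or stannyl radicals. On this point the alternative is the equal or the better of the chosen plan, which needs masking and unmasking (steps 3, 20 and 21). C11 needs no stereocontrol, because the radical loses its configuration and only the cis-fused ring can close. The isobutyrate is already in place.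
- Against it here: ring C fused to a fully substituted cyclobutane carrying iodide and Z-alkenylboronate must be built first, without the rigid bicyclic scaffold that holds the two arms together. The carbonylative coupling must close a strained bridged ring in competition with hydrodeiodination and CO-free coupling.
- Comparison: the alternative is more convergent at the end but should be longer overall, because in the chosen plan one cycloaddition delivers rings A and B together. Mechanistically it relies on a radical/palladium cascade at a hindered secondary centre, against two polar additions to aldehydes in the chosen plan.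

Key step: step 15

Remark: in all bicyclic and tricyclic compounds the labels C1–C11 are those defined at the top.
Remark: the enone is carried as a C1 silyl ether with an exocyclic C3 methylene through steps 7 to 20, because nitronates can add to enones and stannyl radicals open cyclobutyl enones; 19 and 22 therefore have the carbon skeletons of the bicyclo[3.1.1]heptenone C7,C9-dialdehyde and of the 8-nitro-7,9-diol with the enone masked.
Remark: the key step creates three stereocentres (C7, C8, C9), not two; C8 is deleted in step 17, and C7 and C9 are S in the nitro compounds and R afterwards without any change in geometry (C8 loses CIP priority).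
Remark: the catalyst antipodes in steps 2 and 15 are those that give the (5S)-aldol and Re-face attack on the formyl groups; base-mediated equilibration is not used in step 15 because it cannot distinguish the two near-mirror anti arrays.

## Route

Step 1
Reactants: 1 methyl 3-methylbut-2-enoate
Product: 2 tert-butyl[(1-methoxy-3-methylbuta-1,3-dien-1-yl)oxy]dimethylsilane
Conditions: LiN(i-Pr)2, THF, −78 °C; TBSCl, DMPU, −78 °C to rt
Reagents that add atoms: tert-butyldimethylsilyl chloride, CC(C)(C)[Si](C)(C)Cl
Why: Kinetic γ-deprotonation of the enoate gives the lithium dienolate, which is silylated on oxygen (standard preparation of ester-derived silyl dienol ethers); the ketene acetal geometry is irrelevant because both isomers react through the same open transition state in step 2.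

Step 2
Reactants: 2 tert-butyl[(1-methoxy-3-methylbuta-1,3-dien-1-yl)oxy]dimethylsilane; 3 3-methylbut-2-enal
Product: 4 methyl (2E,5S)-5-hydroxy-3,7-dimethylocta-2,6-dienoate
Conditions: SiCl4, chiral bisphosphoramide (2 mol %; two N,N′-dimethyl-1,1′-binaphthyl-2,2′-diamine-derived cyclic phosphoramide units joined through their exocyclic N-methyl nitrogens by a pentane-1,5-diyl chain), i-Pr2NEt (cat.), CH2Cl2, −78 °C; aq. NaHCO3/KF
Reagents that add atoms: none
Why: Catalytic enantioselective vinylogous Mukaiyama aldol reaction: the phosphoramide-bound chlorosilyl cation activates the conjugated aldehyde and the dienol ether attacks through its γ-carbon, forming C1–C2 and the E-enoate. The catalyst antipode is chosen for Si-face attack, which sets C1 as S; this single stereocentre later controls all ring stereocentres.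

Step 3
Reactants: 4 methyl (2E,5S)-5-hydroxy-3,7-dimethylocta-2,6-dienoate
Product: 5 methyl (2E,5S)-5-[(tert-butyldimethylsilyl)oxy]-3,7-dimethylocta-2,6-dienoate
Conditions: TBSOTf, 2,6-lutidine, CH2Cl2, −78 to 0 °C
Reagents that add atoms: tert-butyldimethylsilyl trifluoromethanesulfonate, CC(C)(C)[Si](C)(C)OS(=O)(=O)C(F)(F)F
Why: Routine silylation of a secondary allylic alcohol; a silyl ether is the least electron-withdrawing protecting group available, which matters for the alkene in step 7, and it lasts until step 20.

Step 4
Reactants: 5 methyl (2E,5S)-5-[(tert-butyldimethylsilyl)oxy]-3,7-dimethylocta-2,6-dienoate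
Product: 6 methyl (2E,5S,6E)-5-[(tert-butyldimethylsilyl)oxy]-8-hydroxy-3,7-dimethylocta-2,6-dienoate
Conditions: SeO2 (0.3 equiv), t-BuOOH, salicylic acid (cat.), CH2Cl2, rt
Reagents that add atoms: tert-butyl hydroperoxide, CC(C)(C)OO (terminal oxygen source; the oxygen is passed on through SeO2, O=[Se]=O)
Why: Allylic oxidation by SeO2 (ene reaction, then [2,3]-sigmatropic shift) attacks the electron-rich trisubstituted alkene at a methyl group of its disubstituted end and is E-selective, so the new CH2OH (C9) is trans to the chain and the remaining methyl cis to it. The enoate alkene is deactivated; the reaction is stopped at the alcohol stage.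

Step 5
Reactants: 6 methyl (2E,5S,6E)-5-[(tert-butyldimethylsilyl)oxy]-8-hydroxy-3,7-dimethylocta-2,6-dienoate
Product: 7 methyl (2E,5S,6E)-5,8-bis[(tert-butyldimethylsilyl)oxy]-3,7-dimethylocta-2,6-dienoate
Conditions: TBSCl, imidazole, DMF, rt
Reagents that add atoms: tert-butyldimethylsilyl chloride, CC(C)(C)[Si](C)(C)Cl
Why: Standard silylation of a primary alcohol; it masks O9 during acid chloride formation and ketene generation.

Step 6
Reactants: 7 methyl (2E,5S,6E)-5,8-bis[(tert-butyldimethylsilyl)oxy]-3,7-dimethylocta-2,6-dienoate
Product: 8 (2E,5S,6E)-5,8-bis[(tert-butyldimethylsilyl)oxy]-3,7-dimethylocta-2,6-dienoic acid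
Conditions: LiOH, THF/MeOH/H2O, rt; 1 M HCl to pH 4, 0 °C
Reagents that add atoms: lithium hydroxide, [Li+].[OH-]
Why: Saponification of the methyl ester; the silyl ethers and both alkenes are stable to LiOH at room temperature, and acidification is stopped at pH 4 to protect the allylic silyl ethers.

Step 7
Reactants: 8 (2E,5S,6E)-5,8-bis[(tert-butyldimethylsilyl)oxy]-3,7-dimethylocta-2,6-dienoic acid
Product: 11 bicyclic cyclobutanone (C5 ketone; C1 silyloxy on the C5 side; C3 methylidene; C10 with methyl toward the C1–C3 bridge and C9H2OTBS toward C5), via acid chloride 9 (not isolated), via vinylketene 10 (not isolated)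
Conditions: 1-chloro-N,N,2-trimethylprop-1-en-1-amine, CH2Cl2, 0 °C; then slow addition to Et3N, PhMe, 110 °C (0.01 M)
Reagents that add atoms: none
Why: Neutral acid chloride formation and base-induced 1,4-elimination of HCl through the methyl group cis to the acyl group give vinylketene 10, which undergoes the intramolecular crossed [2+2] cycloaddition known for geranic-acid-type substrates: the ketene carbonyl carbon (C5) bonds to C11 and the ketene α-carbon (C4) to the more substituted C10. The addition is suprafacial on the alkene, so its E geometry places the C10 methyl toward the three-carbon bridge and C9 toward the C5 bridge. The C1 stereocentre selects the alkene face by allylic 1,3-strain (its hydrogen eclipses the alkene on the side of the cis methyl), which puts the silyloxy group on the C5 side and fixes C4, C10 and C11 as in 30; any minor diastereomer belongs to the mirror-image core and is removed here.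

Step 8
Reactants: 11 bicyclic cyclobutanone
Product: 12 C9 alcohol (as 11 with free C9H2OH; C1 silyl ether kept)
Conditions: HF·pyridine, pyridine, THF, 0 °C
Reagents that add atoms: none
Why: Buffered fluoride cleaves the primary silyl ether much faster than the hindered secondary one at C1 (selective desilylation by steric differentiation). The freed hydroxyl may add reversibly to the strained C5 carbonyl, which does not interfere because acylation drains the open form.

Step 9
Reactants: 12 C9 alcohol; 13 2-bromo-2-methylpropanoyl bromide
Product: 14 O9 2-bromo-2-methylpropanoate of 12
Conditions: pyridine, CH2Cl2, 0 °C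
Reagents that add atoms: none
Why: Acylation of a primary alcohol with an acyl bromide and pyridine; it places C6, C7 and the gem-dimethyl group on O9, ready for intramolecular delivery.

Step 10
Reactants: 14 O9 2-bromo-2-methylpropanoate
Product: 15 C5-hydroxy lactone (seven-membered lactone O9–C7(=O)–C6Me2–C5; tertiary hydroxyl on the outer face of C5)
Conditions: SmI2 (2.5 equiv), THF, −78 to 0 °C; aq. NH4Cl
Reagents that add atoms: none
Why: Intramolecular Reformatsky reaction: SmI2 reduces the tertiary bromide to a samarium ester enolate, which adds to the non-enolisable, strain-activated cyclobutanone and closes the seven-membered lactone (7-exo-trig). Because the enolate is tied to C9, which sits on the C5 side of C10, C6 can only reach the face of C5 that points toward C9; the C5–C6 bond therefore forms syn to C9 and the hydroxyl ends on the outer face.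

Step 11
Reactants: 15 C5-hydroxy lactone
Product: 16 C5 methyl oxalate of 15
Conditions: ClC(O)CO2Me, DMAP, CH2Cl2, 0 °C to rt
Reagents that add atoms: methyl chlorooxoacetate, COC(=O)C(=O)Cl
Why: Acylation of the tertiary alcohol with the small, highly electrophilic oxalyl monoester chloride gives the methyl oxalate, the standard radical precursor for tertiary alcohols; elimination cannot compete because the only β-hydrogens are at bridgeheads.

Step 12
Reactants: 16 C5 methyl oxalate
Product: 17 lactone with C5–H (C6 syn to C9; C5 configured as in 30)
Conditions: Bu3SnH, AIBN, PhMe, 110 °C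
Reagents that add atoms: none
Why: Radical deoxygenation of a tertiary alcohol through its methyl oxalate (Barton–McCombie type): the stannyl radical adds to the oxalate, the C5–O bond breaks and the tertiary cyclobutyl radical takes hydrogen from Bu3SnH. C6 is locked on the C9 side by the lactone bridge, so hydrogen can enter only at the outer position, which gives the C5 configuration of 30.

Step 13
Reactants: 17 lactone with C5–H
Product: 18 diol (C7H2OH on C6, C9H2OH on C10)
Conditions: LiAlH4, THF, 0 °C
Reagents that add atoms: none
Why: LiAlH4 reduces the lactone to the diol in one step; the silyl ether and the unactivated alkene are inert.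

Step 14
Reactants: 18 diol
Product: 19 C7,C9-dialdehyde (C1 silyl ether, C3 methylidene; masked-enone form of the bicyclo[3.1.1]heptenone dialdehyde)
Conditions: (COCl)2, DMSO, CH2Cl2, −78 °C; Et3N
Reagents that add atoms: none
Why: Swern oxidation of both neopentyl-type primary alcohols; the aldehydes have no α-hydrogen and cannot epimerise or self-condense, and the cold non-aqueous conditions spare the silyl ether.

Step 15
Reactants: 19 C7,C9-dialdehyde; 20 nitromethane
Product: 22 (7S,8S,9S)-8-nitro-7,9-diol (ring C closed; C1 silyl ether, C3 methylidene), via C9 nitroaldol mono-adduct 21 (not isolated)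
Conditions: 20 (1.1 equiv), Cu(OAc)2·H2O (10 mol %), 2,2′-(propane-2,2-diyl)bis(3a,8a-dihydro-8H-indeno[1,2-d]oxazole) (single enantiomer, 11 mol %), i-Pr2NEt (10 mol %), EtOH, 0 °C to rt
Reagents that add atoms: none
Why: Nitroaldol (Henry) reaction run twice in one flask: acetate on divalent copper, helped by the amine, deprotonates 20, the copper-bound nitronate adds to the copper-bound formyl group at C9 (the aldehyde on the pinned-back ring carbon, expected to react first) to give 21, and the nitronate of the new nitromethyl arm then adds to the C7 formyl group held beside it on the same face of ring B. The closest known reactions are the cyclisation of dialdehydes with nitromethane to nitro cyclitols and nitro sugars and the copper–bis(oxazoline)-catalysed enantioselective Henry addition to α-branched aldehydes. Ring C closes in a 7-exo-trig mode; because C5 and C10 hold both arms syn on a rigid scaffold the effective molarity is high, which is why ring closure should outrun a second intermolecular addition when only 1.1 equiv of 20 is present. C9 is set by the ligand, whose antipode is chosen to direct the nitronate to the Re face of the formyl group; C7 is set in the ring closure, where the same Re preference of the ligand corresponds to the anti (7S,9S) array; C8 is an epimerisable nitro-bearing centre that settles thermodynamically and is deleted later, so either configuration is acceptable. Reagent control is needed because the near mirror plane of the core through C2, C5 and C10 leaves the substrate almost unable to tell the (7S,9S) array from its mirror-related array, and equilibration with a strong base would level them. Both aldehydes lack α-hydrogens, so no aldol reaction or epimerisation competes, and the enone is masked, so no conjugate addition of nitronate can occur. Strong base and long reaction times are avoided, since retro-nitroaldol reaction would erase the catalyst-derived configurations. Three stereocentres are created (C7, C8, C9), two of which persist in 30.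

Step 16
Reactants: 22 (7S,8S,9S)-8-nitro-7,9-diol
Product: 23 7,9-bis(trimethylsilyl) ether of 22
Conditions: 1-(trimethylsilyl)imidazole, CH2Cl2, rt
Reagents that add atoms: 1-(trimethylsilyl)imidazole, C[Si](C)(C)n1ccnc1
Why: Near-neutral silylation with the N-silylimidazole caps both hydroxyls so that no alkoxide can start a retro-nitroaldol reaction in the hot radical step; no base strong enough to form a nitronate is present.

Step 17
Reactants: 23 7,9-bis(trimethylsilyl) ether
Product: 25 (7R,9R)-7,9-diol (C8H2; C1 silyl ether, C3 methylidene), via denitrated bis-silyl ether 24 (not isolated)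
Conditions: Bu3SnH (excess), AIBN, PhMe, 110 °C; then K2CO3, MeOH, rt
Reagents that add atoms: none
Why: Radical denitration: the stannyl radical adds to the nitro group, the C8–N bond breaks and the secondary radical is reduced by Bu3SnH, leaving C8 as the CH2 of 30; with the enone masked, 23 holds no radical acceptor. Methanolysis then removes the two trimethylsilyl groups while the tert-butyldimethylsilyl ether at C1 stays.

Step 18
Reactants: 25 (7R,9R)-7,9-diol
Product: 26 9-isobutyrate of 25 (O7–H free)
Conditions: (i-PrCO)2O (1.05 equiv), DMAP (cat.), Et3N, CH2Cl2, −20 °C
Reagents that add atoms: isobutyric anhydride, CC(C)C(=O)OC(=O)C(C)C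
Why: DMAP-catalysed acylation under stoichiometric control: O9–H is flanked by the ring-fused C10, whose two ring bonds are pinned back by the four-membered ring, whereas O7–H is flanked by the freely rotating gem-dimethyl carbon C6, so the first acyl group is expected to go to O9. Low temperature limits 1,3-acyl migration.

Step 19
Reactants: 26 9-isobutyrate
Product: 27 7-methacrylate 9-isobutyrate (C1 silyl ether)
Conditions: methacrylic anhydride, DMAP, Et3N, BHT (cat.), CH2Cl2, rt
Reagents that add atoms: methacrylic anhydride, CC(=C)C(=O)OC(=O)C(C)=C
Why: Acylation of the remaining hindered secondary alcohol with excess anhydride and DMAP; the radical inhibitor prevents polymerisation of the methacrylate.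

Step 20
Reactants: 27 7-methacrylate 9-isobutyrate (C1 silyl ether)
Product: 28 C1 alcohol (7-methacrylate 9-isobutyrate, C3 methylidene)
Conditions: HF·pyridine, THF, rt
Reagents that add atoms: none
Why: Fluoride cleavage of the silyl ether under buffered acidic conditions that leave both esters and the methacrylate untouched.

Step 21
Reactants: 28 C1 alcohol
Product: 30 CNP0214356.1, via deconjugated ketone 29 (not isolated)
Conditions: DMP, NaHCO3, CH2Cl2, rt; then DBU (0.2 equiv), rt
Reagents that add atoms: none
Why: Dess–Martin oxidation of the secondary alcohol gives the β,γ-unsaturated ketone 29; catalytic amidine base then moves the exocyclic double bond into conjugation through the doubly activated C2 methylene (the only enolisable position, since C11 is a bridgehead), giving the trisubstituted enone of 30. No stereocentre is touched.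

## Compound list

1 | methyl 3-methylbut-2-enoate | COC(=O)C=C(C)C | starting material
2 | tert-butyl[(1-methoxy-3-methylbuta-1,3-dien-1-yl)oxy]dimethylsilane (ketene acetal geometry not fixed; both isomers react alike) | C=C(C)C=C(OC)O[Si](C)(C)C(C)(C)C | intermediate
3 | 3-methylbut-2-enal | CC(C)=CC=O | starting material
4 | methyl (2E,5S)-5-hydroxy-3,7-dimethylocta-2,6-dienoate | COC(=O)/C=C(\C)C[C@H](O)C=C(C)C | intermediate
5 | methyl (2E,5S)-5-[(tert-butyldimethylsilyl)oxy]-3,7-dimethylocta-2,6-dienoate | COC(=O)/C=C(\C)C[C@H](O[Si](C)(C)C(C)(C)C)C=C(C)C | intermediate
6 | methyl (2E,5S,6E)-5-[(tert-butyldimethylsilyl)oxy]-8-hydroxy-3,7-dimethylocta-2,6-dienoate | COC(=O)/C=C(\C)C[C@H](O[Si](C)(C)C(C)(C)C)/C=C(\C)CO | intermediate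
7 | methyl (2E,5S,6E)-5,8-bis[(tert-butyldimethylsilyl)oxy]-3,7-dimethylocta-2,6-dienoate | COC(=O)/C=C(\C)C[C@H](O[Si](C)(C)C(C)(C)C)/C=C(\C)CO[Si](C)(C)C(C)(C)C | intermediate
8 | (2E,5S,6E)-5,8-bis[(tert-butyldimethylsilyl)oxy]-3,7-dimethylocta-2,6-dienoic acid | OC(=O)/C=C(\C)C[C@H](O[Si](C)(C)C(C)(C)C)/C=C(\C)CO[Si](C)(C)C(C)(C)C | intermediate
9 | (2E,5S,6E)-5,8-bis[(tert-butyldimethylsilyl)oxy]-3,7-dimethylocta-2,6-dienoyl chloride | ClC(=O)/C=C(\C)C[C@H](O[Si](C)(C)C(C)(C)C)/C=C(\C)CO[Si](C)(C)C(C)(C)C | intermediate
10 | (5S,6E)-5,8-bis[(tert-butyldimethylsilyl)oxy]-7-methyl-3-methylideneocta-1,6-dien-1-one (vinylketene) | O=C=CC(=C)C[C@H](O[Si](C)(C)C(C)(C)C)/C=C(\C)CO[Si](C)(C)C(C)(C)C | intermediate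
11 | bicyclo[3.1.1]heptanone with C5 ketone bridge, (1S)-silyloxy on the C5 side, C3 methylidene, C10 bearing methyl (toward the C1–C3 bridge) and C9H2OTBS (toward C5); C4, C10, C11 as in 30 | CC(C)(C)[Si](C)(C)OC[C@@]1(C)[C@@H]2[C@@H](O[Si](C)(C)C(C)(C)C)CC(=C)[C@H]1C2=O | intermediate
12 | as 11 with free C9H2OH | OC[C@@]1(C)[C@@H]2[C@@H](O[Si](C)(C)C(C)(C)C)CC(=C)[C@H]1C2=O | intermediate
13 | 2-bromo-2-methylpropanoyl bromide | CC(C)(Br)C(=O)Br | starting material
14 | O9 2-bromo-2-methylpropanoate of 12 | CC(C)(Br)C(=O)OC[C@@]1(C)[C@@H]2[C@@H](O[Si](C)(C)C(C)(C)C)CC(=C)[C@H]1C2=O | intermediate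
15 | seven-membered lactone O9–C7(=O)–C6Me2–C5 with tertiary hydroxyl at C5 on the outer face (C6 syn to C9) | O=C1OC[C@@]2(C)[C@@H]3[C@@H](O[Si](C)(C)C(C)(C)C)CC(=C)[C@H]2[C@]3(O)C1(C)C | intermediate
16 | methyl oxalate of the C5 hydroxyl of 15 | O=C1OC[C@@]2(C)[C@@H]3[C@@H](O[Si](C)(C)C(C)(C)C)CC(=C)[C@H]2[C@]3(OC(=O)C(=O)OC)C1(C)C | intermediate
17 | lactone with C5–H on the outer face (C5 as in 30) | O=C1OC[C@@]2(C)[C@@H]3[C@@H](O[Si](C)(C)C(C)(C)C)CC(=C)[C@H]2[C@@H]3C1(C)C | intermediate
18 | diol: C7H2OH on C6 and C9H2OH on C10 | OC[C@@]1(C)[C@@H]2[C@@H](O[Si](C)(C)C(C)(C)C)CC(=C)[C@H]1[C@@H]2C(C)(C)CO | intermediate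
19 | C7,C9-dialdehyde with (1S)-silyloxy and C3 methylidene (masked-enone form of the bicyclo[3.1.1]heptenone dialdehyde) | O=C[C@@]1(C)[C@@H]2[C@@H](O[Si](C)(C)C(C)(C)C)CC(=C)[C@H]1[C@@H]2C(C)(C)C=O | intermediate
20 | nitromethane | C[N+](=O)[O-] | starting material
21 | mono-adduct: (9S)-carbinol with C8H2NO2 on C9, C7 formyl group intact | [O-][N+](=O)C[C@@H](O)[C@@]1(C)[C@@H]2[C@@H](O[Si](C)(C)C(C)(C)C)CC(=C)[C@H]1[C@@H]2C(C)(C)C=O | intermediate
22 | (7S,8S,9S)-8-nitro-7,9-diol, ring C closed, C1 silyl ether, C3 methylidene (masked-enone form of the 8-nitro longipinenone 7,9-diol) | O[C@@H]1[C@H]([N+](=O)[O-])[C@@H](O)[C@@]2(C)[C@@H]3[C@@H](O[Si](C)(C)C(C)(C)C)CC(=C)[C@H]2[C@@H]3C1(C)C | intermediate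
23 | 7,9-bis(trimethylsilyl) ether of 22 | C[Si](C)(C)O[C@@H]1[C@H]([N+](=O)[O-])[C@@H](O[Si](C)(C)C)[C@@]2(C)[C@@H]3[C@@H](O[Si](C)(C)C(C)(C)C)CC(=C)[C@H]2[C@@H]3C1(C)C | intermediate
24 | 7,9-bis(trimethylsilyl) ether with C8H2 (nitro group removed) | C[Si](C)(C)O[C@@H]1C[C@@H](O[Si](C)(C)C)[C@@]2(C)[C@@H]3[C@@H](O[Si](C)(C)C(C)(C)C)CC(=C)[C@H]2[C@@H]3C1(C)C | intermediate
25 | (7R,9R)-7,9-diol, C1 silyl ether, C3 methylidene | O[C@@H]1C[C@@H](O)[C@@]2(C)[C@@H]3[C@@H](O[Si](C)(C)C(C)(C)C)CC(=C)[C@H]2[C@@H]3C1(C)C | intermediate
26 | 9-isobutyrate of 25 | O[C@@H]1C[C@@H](OC(=O)C(C)C)[C@@]2(C)[C@@H]3[C@@H](O[Si](C)(C)C(C)(C)C)CC(=C)[C@H]2[C@@H]3C1(C)C | intermediate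
27 | 7-methacrylate 9-isobutyrate, C1 silyl ether | C=C(C)C(=O)O[C@@H]1C[C@@H](OC(=O)C(C)C)[C@@]2(C)[C@@H]3[C@@H](O[Si](C)(C)C(C)(C)C)CC(=C)[C@H]2[C@@H]3C1(C)C | intermediate
28 | 7-methacrylate 9-isobutyrate with free (1S)-hydroxyl and C3 methylidene | C=C(C)C(=O)O[C@@H]1C[C@@H](OC(=O)C(C)C)[C@@]2(C)[C@@H]3[C@@H](O)CC(=C)[C@H]2[C@@H]3C1(C)C | intermediate
29 | 7-methacrylate 9-isobutyrate with C1 ketone and C3 methylidene (β,γ-unsaturated ketone) | C=C(C)C(=O)O[C@@H]1C[C@@H](OC(=O)C(C)C)[C@@]2(C)[C@@H]3C(=O)CC(=C)[C@H]2[C@@H]3C1(C)C | intermediate
30 | CNP0214356.1, (4R,5S,7R,9R,10R,11R)-longipin-2-en-1-one 7-methacrylate 9-isobutyrate | C=C(C)C(=O)O[C@@H]1C[C@@H](OC(=O)C(C)C)[C@@]2(C)[C@@H]3C(=O)C=C(C)[C@H]2[C@@H]3C1(C)C | target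

## Step count and least certain steps

Total: 21 steps. Longest linear sequence: 21 steps (1 → 2 → 4 → … → 30); the route is linear, with 3, 13 and 20 entering in steps 2, 9 and 15.

**Step 15 (key step).** The most likely failure is loss of reagent control in the ring-closing addition, or partial equilibration by retro-nitroaldol reaction. Either gives poor or wrong facial selectivity at C7 (or C9), because the intramolecular addition is constrained by the tether and the substrate has almost no facial bias of its own. A second intermolecular addition of 20 is a lesser risk. The fallback resets the configuration by reagent-controlled reduction instead of reagent-controlled addition. The isomer mixture is taken unchanged through steps 16 and 17. The fallback sets out from 25 obtained as a mixture of C7/C9 isomers, which is oxidised with DMP to the 7,9-dione F1, so that all isomers converge. Corey–Bakshi–Shibata reduction of both carbonyl groups (BH3·SMe2, (S)-1-methyl-3,3-diphenyltetrahydro-1H,3H-pyrrolo[1,2-c][1,3,2]oxazaborole, THF, −20 °C) should then give the (7R,9R)-anti diol, since each ketone has a quaternary carbon as large and C8H2 as small substituent. The fallback comes back to the route at 25.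

**Step 7.** The most likely failure is sluggish cycloaddition of an alkene that carries two allylic oxygens, so that ketene dimerisation or oligomerisation takes over; incomplete facial selection by C1 is a second risk. The fallback uses a more electrophilic cumulene and sets out from 8. Coupling with dimethylamine gives the N,N-dimethylamide F2. Tf2O and 2,4,6-collidine convert it into the vinylketeniminium triflate F3, which should add to the alkene in the same crossed sense to give the cyclobutaniminium triflate F4. Aqueous NaHCO3 hydrolyses F4, and the fallback comes back at 11.

**Step 10.** The most likely failure is protonation of the samarium enolate before it adds to the ketone, which is shielded by the C1 silyl ether, or retro-aldol opening on work-up. The fallback replaces reductive enolate formation by a base-mediated aldol addition and sets out from 12. Acylation with isobutyryl chloride gives the isobutyrate F5, the same compound that simple reduction of the bromide would leave. Deprotonation with LiN(i-Pr)2 (THF, −78 °C) and intramolecular addition of the lithium enolate to the non-enolisable ketone come back to the route at 15.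

**Step 17.** The most likely failure is slow C–N homolysis at an unactivated secondary carbon, so that the chain stalls and thermal retro-nitroaldol reaction or elimination competes at 110 °C. The fallback activates the nitro group as an α-nitro ketone and sets out from 22. Oxidation with DMP gives the 8-nitro-7,9-dione F6, whose doubly activated nitro group is removed by Bu3SnH/AIBN at 80 °C to give the 7,9-dione F1. Reduction as described under step 15 comes back at 25.

**Step 18.** The most likely failure is insufficient discrimination between the two hindered secondary hydroxyls, or 1,3-acyl migration under the basic conditions. The fallback inverts the order of the acylations if O7–H proves the more reactive, and sets out from 25. Methacrylic anhydride (1.05 equiv, DMAP, −20 °C) gives the 7-methacrylate F7, and isobutyric anhydride then acylates O9–H, coming back at 27. In either order a wrongly acylated monoester can be returned to 25 by methanolysis.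

## Further compounds

F1 | step 15 | 7,9-dione (C8H2 between two ketones; C1 silyl ether, C3 methylidene) | O=C1CC(=O)[C@@]2(C)[C@@H]3[C@@H](O[Si](C)(C)C(C)(C)C)CC(=C)[C@H]2[C@@H]3C1(C)C
F2 | step 7 | (2E,5S,6E)-5,8-bis[(tert-butyldimethylsilyl)oxy]-N,N,3,7-tetramethylocta-2,6-dienamide | CN(C)C(=O)/C=C(\C)C[C@H](O[Si](C)(C)C(C)(C)C)/C=C(\C)CO[Si](C)(C)C(C)(C)C
F3 | step 7 | vinylketeniminium triflate (N,N-dimethyliminium analogue of 10) | C[N+](C)=C=CC(=C)C[C@H](O[Si](C)(C)C(C)(C)C)/C=C(\C)CO[Si](C)(C)C(C)(C)C.[O-]S(=O)(=O)C(F)(F)F
F4 | step 7 | cyclobutaniminium triflate (N,N-dimethyliminium analogue of 11 at C5) | CC(C)(C)[Si](C)(C)OC[C@@]1(C)[C@@H]2[C@@H](O[Si](C)(C)C(C)(C)C)CC(=C)[C@H]1C2=[N+](C)C.[O-]S(=O)(=O)C(F)(F)F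
F5 | step 10 | O9 isobutyrate of 12 | CC(C)C(=O)OC[C@@]1(C)[C@@H]2[C@@H](O[Si](C)(C)C(C)(C)C)CC(=C)[C@H]1C2=O
F6 | step 17 | 8-nitro-7,9-dione (C8 configurationally labile, not specified) | O=C1C([N+](=O)[O-])C(=O)[C@@]2(C)[C@@H]3[C@@H](O[Si](C)(C)C(C)(C)C)CC(=C)[C@H]2[C@@H]3C1(C)C
F7 | step 18 | 7-methacrylate of 25 (O9–H free) | C=C(C)C(=O)O[C@@H]1C[C@@H](O)[C@@]2(C)[C@@H]3[C@@H](O[Si](C)(C)C(C)(C)C)CC(=C)[C@H]2[C@@H]3C1(C)C
A1 | alternative 1 | bicyclo[3.1.1]heptenone with C10 isopropenyl and C5 2-(tert-butyldimethylsilyloxy)ethyl arms | C=C(C)[C@@]1(C)[C@@H]2C(=O)C=C(C)[C@H]1[C@@H]2CCO[Si](C)(C)C(C)(C)C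
A2 | alternative 1 | 3-methylcyclohex-2-enone with C10 methyl and isopropenyl and, on C4, the C5 secondary tosylate carrying the silyloxyethyl chain | C=C(C)[C@@]1(C)CC(=O)C=C(C)[C@H]1[C@H](OS(=O)(=O)c2ccc(C)cc2)CCO[Si](C)(C)C(C)(C)C
A3 | alternative 2 | bicyclo[3.1.1]heptenone C10 methyl ester with C5 1,1-dimethylallyl arm | COC(=O)[C@@H]1[C@@H]2C(=O)C=C(C)[C@H]1[C@@H]2C(C)(C)C=C
A4 | alternative 2 | α-bromo bicyclo[3.2.1]octenedione (C9 ketone bonded to C4 and to bromine-bearing C10) | O=C1[C@H](Br)[C@@H]2C(=O)C=C(C)[C@H]1[C@@H]2C(C)(C)C=C
A5 | alternative 3 | longipinenone 9-isobutyrate 7-silyl ether | CC(C)(C)[Si](C)(C)O[C@@H]1C[C@@H](OC(=O)C(C)C)[C@@]2(C)[C@@H]3C(=O)C=C(C)[C@H]2[C@@H]3C1(C)C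
A6 | alternative 3 | C11 cyclobutyl iodide with Z-alkenyl pinacolboronate on C4 (C11 configuration immaterial) | CC(C)(C)[Si](C)(C)O[C@@H]1C[C@@H](OC(=O)C(C)C)[C@@]2(C)C(I)[C@@H](C1(C)C)[C@@H]2/C(C)=C\B3OC(C)(C)C(C)(C)O3
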